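The upper C ring (O1–C2–C3–C4–C4a–C8a) is closed at C2–C3 by an enantioselective rhodium-carbenoid C–H insertion. The disconnection exploits that C2 bears both O1 and the catechol B ring, so it can begin as the hydridic OCH2 of an aryl 3,4-bis(benzyloxy)benzyl ether, while C3 adjoins C4, carried as the A-ring ketone that supports a diazo carbon. One operation closes the pyranone and sets C2 under catalyst control; the precursor is an acyclic ortho-(benzyloxy)aryl diazomethyl ketone. Rubottom oxidation (C3–OH), reduction and C4-cation Friedel–Crafts coupling with C8-bromo-capped gallocatechin finish the 4α→6 dimer.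

Key step: step 3

Assumption: the enantiomer of the dirhodium catalyst in step 3 is taken to be the one that leads to the (2S)-flavanone.
Assumption: (+)-gallocatechin (2R,3S), ketone 1 and benzylic chloride 2 are taken as purchasable; dimethyldioxirane is used as its freshly prepared acetone solution.

Step 1
Reactants: 1 1-[4-(benzyloxy)-2-hydroxyphenyl]ethan-1-one; 2 1,2-bis(benzyloxy)-4-(chloromethyl)benzene
Product: 3 1-[4-(benzyloxy)-2-{[3,4-bis(benzyloxy)benzyl]oxy}phenyl]ethan-1-one
Conditions: K2CO3, KI (cat.), DMF, 60 °C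
Reagents that add atoms: none
Why: Williamson ether synthesis; the phenoxide of 1 displaces the benzylic chloride (iodide catalysis), and no stereocentre is involved.

Step 2
Reactants: 3 1-[4-(benzyloxy)-2-{[3,4-bis(benzyloxy)benzyl]oxy}phenyl]ethan-1-one
Product: 5 1-[4-(benzyloxy)-2-{[3,4-bis(benzyloxy)benzyl]oxy}phenyl]-2-diazoethan-1-one, via trifluoroacetyl diketone 4 (not isolated)
Conditions: LiHMDS, THF, −78 °C, then CF3CO2CH2CF3; then MsN3, Et3N, H2O, MeCN, rt
Reagents that add atoms: 2,2,2-trifluoroethyl trifluoroacetate FC(F)(F)COC(=O)C(F)(F)F (trifluoroacetyl group, present in 4 only); mesyl azide CS(=O)(=O)N=[N+]=[N-] (the two diazo nitrogens)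
Why: Claisen-type trifluoroacetylation of the lithium enolate activates the methyl ketone for Regitz diazo transfer, which proceeds with loss of the trifluoroacetyl group (detrifluoroacetylative diazo transfer) and should leave the ether CH2 groups untouched.

Step 3
Reactants: 5 1-[4-(benzyloxy)-2-{[3,4-bis(benzyloxy)benzyl]oxy}phenyl]-2-diazoethan-1-one
Product: 6 (2S)-7-(benzyloxy)-2-[3,4-bis(benzyloxy)phenyl]-2,3-dihydro-4H-chromen-4-one
Conditions: Rh2(PTTL)4 (1 mol %, the antipode giving 2S), toluene, −20 → 0 °C, slow addition of 5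
Reagents that add atoms: none
Why: Loss of N2 from 5 at the dirhodium centre should give an electrophilic Rh-carbenoid at C3, which inserts into one of the two enantiotopic C2–H bonds of the aryl–O–CH2–aryl ether through a concerted, asynchronous three-centre (hydride-transfer-like) transition state. The closest known reaction type is the Rh(II)-carboxylate-catalysed intramolecular C–H insertion of ortho-alkoxyaryl α-diazoketones to chroman-4-ones, including its enantioselective variants with chiral carboxylate ligands. The C ring closes by 1,6-C–H insertion through a six-membered chair-like array (C3, C4, C4a, C8a, O1, C2); no smaller ring can compete because the atom at position 5 from the carbenoid is O1. The new stereocentre C2 is set by the chiral ligand sphere of the catalyst, which is expected to select the C2–H bond that keeps the dialkoxyphenyl group pseudo-equatorial and away from the ligand walls, giving the (2S)-flavanone. The step needs chemoselectivity for C2–H insertion over oxonium-ylide formation at O1 (followed by a [1,2]-benzyl shift) and over the remote O-benzyl CH2 groups; this is secured by the 3,4-dialkoxyaryl group, which makes C2–H the most hydridic bond within reach, by the acyl-conjugated and therefore weakly basic O1, and by slow addition at low temperature.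

Step 4
Reactants: 6 (2S)-7-(benzyloxy)-2-[3,4-bis(benzyloxy)phenyl]-2,3-dihydro-4H-chromen-4-one
Product: 9 (2R,3R)-7-(benzyloxy)-2-[3,4-bis(benzyloxy)phenyl]-3-hydroxy-2,3-dihydro-4H-chromen-4-one, via silyl enol ether 7 (not isolated), via silyloxy epoxide 8 (not isolated)
Conditions: TMSOTf, Et3N, CH2Cl2, 0 °C; then DMDO, acetone/CH2Cl2, −40 °C; then aq. citric acid, THF, rt
Reagents that add atoms: trimethylsilyl triflate C[Si](C)(C)OS(=O)(=O)C(F)(F)F (silyl group, present in 7 and 8 only); dimethyldioxirane CC1(C)OO1 (the C3 oxygen)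
Why: Soft enolisation to the silyl enol ether avoids a free enolate that could expel O1, and Rubottom oxidation (epoxidation anti to the C2 aryl group, then hydrolytic opening) should set C3 to give the 2,3-trans ketol, which is also the thermodynamic epimer; C2 is spatially unchanged and its descriptor becomes R only through the priority change.

Step 5
Reactants: 9 (2R,3R)-7-(benzyloxy)-2-[3,4-bis(benzyloxy)phenyl]-3-hydroxy-2,3-dihydro-4H-chromen-4-one
Product: 10 (2R,3S,4R)-7-(benzyloxy)-2-[3,4-bis(benzyloxy)phenyl]chromane-3,4-diol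
Conditions: NaBH4, MeOH/THF, 0 °C
Reagents that add atoms: none
Why: Borohydride carbonyl reduction with axial hydride delivery on the half-chair should give the equatorial C4–OH trans to the equatorial C3–OH (2,3-trans-3,4-trans diol); the C4 configuration is not carried beyond step 8.

Step 6
Reactants: 11 (+)-gallocatechin
Product: 12 (2R,3S)-5,7-bis(benzyloxy)-2-[3,4,5-tris(benzyloxy)phenyl]chroman-3-ol
Conditions: BnBr, K2CO3, DMF (degassed), 0 °C → rt
Reagents that add atoms: benzyl bromide BrCc1ccccc1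
Why: Williamson O-alkylation under carbonate conditions should benzylate the five phenols and leave the much less acidic secondary C3–OH free; both stereocentres are untouched.

Step 7
Reactants: 12 (2R,3S)-5,7-bis(benzyloxy)-2-[3,4,5-tris(benzyloxy)phenyl]chroman-3-ol
Product: 13 (2R,3S)-5,7-bis(benzyloxy)-8-bromo-2-[3,4,5-tris(benzyloxy)phenyl]chroman-3-ol
Conditions: NBS, CH2Cl2, −78 °C → rt
Reagents that add atoms: N-bromosuccinimide O=C1CCC(=O)N1Br
Why: Electrophilic aromatic bromination should occur at C8, the most nucleophilic position of the phloroglucinol-type ring (ortho to O1 and 7-OBn, para to 5-OBn), which caps C8 and leaves C6 as the only free nucleophilic site.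

Step 8
Reactants: 10 (2R,3S,4R)-7-(benzyloxy)-2-[3,4-bis(benzyloxy)phenyl]chromane-3,4-diol; 13 (2R,3S)-5,7-bis(benzyloxy)-8-bromo-2-[3,4,5-tris(benzyloxy)phenyl]chroman-3-ol
Product: 14 (2R,3S,4S)-7-(benzyloxy)-2-[3,4-bis(benzyloxy)phenyl]-4-{(2R,3S)-5,7-bis(benzyloxy)-8-bromo-3-hydroxy-2-[3,4,5-tris(benzyloxy)phenyl]chroman-6-yl}chroman-3-ol
Conditions: BF3·OEt2 (0.5 equiv), 13 (3 equiv), CH2Cl2, −40 → 0 °C
Reagents that add atoms: none
Why: Lewis-acid ionisation of the para-alkoxybenzylic C4–OH gives a C4 carbocation stabilised by 7-OBn, and Friedel–Crafts alkylation at C6 of 13 anti to the pseudo-equatorial C3–OH of the 2,3-trans half-chair should set the 3,4-trans (4α, 4S) configuration.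

Step 9
Reactants: 14 (2R,3S,4S)-7-(benzyloxy)-2-[3,4-bis(benzyloxy)phenyl]-4-{(2R,3S)-5,7-bis(benzyloxy)-8-bromo-3-hydroxy-2-[3,4,5-tris(benzyloxy)phenyl]chroman-6-yl}chroman-3-ol
Product: 15 target
Conditions: H2 (1 atm), Pd(OH)2/C, Et3N, THF/MeOH, rt
Reagents that add atoms: none
Why: Catalytic hydrogenolysis should cleave the eight benzyl ethers and hydrodebrominate C8 in one operation without touching any stereocentre or the interflavan C–C bond.

Compound list
1 | 1-[4-(benzyloxy)-2-hydroxyphenyl]ethan-1-one | CC(=O)c1ccc(OCc2ccccc2)cc1O | starting material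
2 | 1,2-bis(benzyloxy)-4-(chloromethyl)benzene (3,4-bis(benzyloxy)benzyl chloride) | ClCc1ccc(OCc2ccccc2)c(OCc2ccccc2)c1 | starting material
3 | 1-[4-(benzyloxy)-2-{[3,4-bis(benzyloxy)benzyl]oxy}phenyl]ethan-1-one | CC(=O)c1ccc(OCc2ccccc2)cc1OCc1ccc(OCc2ccccc2)c(OCc2ccccc2)c1 | intermediate
4 | 1-[4-(benzyloxy)-2-{[3,4-bis(benzyloxy)benzyl]oxy}phenyl]-4,4,4-trifluorobutane-1,3-dione (not isolated) | O=C(CC(=O)C(F)(F)F)c1ccc(OCc2ccccc2)cc1OCc1ccc(OCc2ccccc2)c(OCc2ccccc2)c1 | intermediate
5 | 1-[4-(benzyloxy)-2-{[3,4-bis(benzyloxy)benzyl]oxy}phenyl]-2-diazoethan-1-one | [N-]=[N+]=CC(=O)c1ccc(OCc2ccccc2)cc1OCc1ccc(OCc2ccccc2)c(OCc2ccccc2)c1 | intermediate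
6 | (2S)-7-(benzyloxy)-2-[3,4-bis(benzyloxy)phenyl]-2,3-dihydro-4H-chromen-4-one | C(c1ccccc1)Oc1ccc2c(c1)O[C@H](c1ccc(OCc3ccccc3)c(OCc3ccccc3)c1)CC2=O | intermediate
7 | (2S)-7-(benzyloxy)-2-[3,4-bis(benzyloxy)phenyl]-4-(trimethylsilyloxy)-2H-chromene (not isolated) | C(c1ccccc1)Oc1ccc2c(c1)O[C@H](c1ccc(OCc3ccccc3)c(OCc3ccccc3)c1)C=C2O[Si](C)(C)C | intermediate
8 | 3,4-epoxide of 7, oxirane oxygen anti to the C2 aryl group, OSiMe3 on C4 (not isolated) | C(c1ccccc1)Oc1ccc2c(c1)O[C@H](c1ccc(OCc3ccccc3)c(OCc3ccccc3)c1)[C@H]3O[C@@]23O[Si](C)(C)C | intermediate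
9 | (2R,3R)-7-(benzyloxy)-2-[3,4-bis(benzyloxy)phenyl]-3-hydroxy-2,3-dihydro-4H-chromen-4-one | C(c1ccccc1)Oc1ccc2c(c1)O[C@H](c1ccc(OCc3ccccc3)c(OCc3ccccc3)c1)[C@@H](O)C2=O | intermediate
10 | (2R,3S,4R)-7-(benzyloxy)-2-[3,4-bis(benzyloxy)phenyl]chromane-3,4-diol | C(c1ccccc1)Oc1ccc2c(c1)O[C@H](c1ccc(OCc3ccccc3)c(OCc3ccccc3)c1)[C@@H](O)[C@@H]2O | intermediate
11 | (+)-gallocatechin, (2R,3S)-2-(3,4,5-trihydroxyphenyl)chromane-3,5,7-triol | c1c(O)cc2c(c1O)C[C@H](O)[C@@H](c1cc(O)c(O)c(O)c1)O2 | starting material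
12 | (2R,3S)-5,7-bis(benzyloxy)-2-[3,4,5-tris(benzyloxy)phenyl]chroman-3-ol | c1c(OCc3ccccc3)cc2c(c1OCc1ccccc1)C[C@H](O)[C@@H](c1cc(OCc3ccccc3)c(OCc3ccccc3)c(OCc3ccccc3)c1)O2 | intermediate
13 | (2R,3S)-5,7-bis(benzyloxy)-8-bromo-2-[3,4,5-tris(benzyloxy)phenyl]chroman-3-ol | c1c(OCc3ccccc3)c(Br)c2c(c1OCc1ccccc1)C[C@H](O)[C@@H](c1cc(OCc3ccccc3)c(OCc3ccccc3)c(OCc3ccccc3)c1)O2 | intermediate
14 | octa-O-benzyl-8-bromo derivative of the target, (2R,3S,4S) upper unit and (2R,3S) lower unit | C(c1ccccc1)Oc1ccc2c(c1)O[C@H](c1ccc(OCc3ccccc3)c(OCc3ccccc3)c1)[C@@H](O)[C@@H]2c1c(OCc3ccccc3)c(Br)c2c(c1OCc1ccccc1)C[C@H](O)[C@@H](c1cc(OCc3ccccc3)c(OCc3ccccc3)c(OCc3ccccc3)c1)O2 | intermediate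
15 | target | Oc1ccc2c(c1)O[C@H](c1ccc(O)c(O)c1)[C@@H](O)[C@@H]2c1c(O)cc2c(c1O)C[C@H](O)[C@@H](c1cc(O)c(O)c(O)c1)O2 | target

Total step count: 9. Longest linear sequence: 7 steps (steps 1, 2, 3, 4, 5, 8, 9).

Steps most likely to fail

Step 3. The carbenoid may be intercepted by the lone pair of O1 (oxonium ylide, then [1,2]-shift of the benzyl group to a 2-benzylbenzofuran-3-one), or the catalyst may discriminate the two enantiotopic C2–H bonds poorly. The fallback keeps the same C2–C3 ring closure but uses oxocarbenium/enol polarity. It sets out from ketone 3: isopropenyl acetate with catalytic TsOH should give the enol acetate F1. DDQ (2,6-dichloropyridine, LiClO4, 4 Å MS, 1,2-dichloroethane) should oxidise the electron-rich 3,4-bis(benzyloxy)benzyl ether C–H to the aryl oxocarbenium ion, which the enol acetate captures in a 6-endo cyclisation to the racemic flavanone F2. Kinetic resolution by Noyori-type asymmetric transfer hydrogenation (the Ru–TsDPEN antipode that reduces the (2R)-ketone faster, HCO2H/Et3N, run just past half conversion) should leave the (2S)-ketone, separable from the cis-flavan-4-ol F3. The route is rejoined at 6.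

Step 8. The C4 cation may be attacked syn to C3–OH (4β epimer), may alkylate the A ring of a second molecule of 10, or may react only slowly with the hindered, bromine-deactivated C6. The fallback replaces simple ionisation by anchimeric control and sets out from 10: Ac2O/pyridine/DMAP should give the 3,4-diacetate F7. TMSOTf (CH2Cl2, −78 °C) ionises the C4 acetate with participation of the C3 acetate (cis-fused dioxolenium ion on the face of O3), so that 13 can attack C4 only anti, giving the 3-O-acetate of the coupled product F8. K2CO3/MeOH removes the acetate and the route is rejoined at 14.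

Step 4. During enolisation the ring may open by β-elimination of the O1 phenoxide, with loss of the C2 configuration, or the silyl enol ether may be hydrolysed before it is oxidised. The fallback installs the C3 oxygen without any enol derivative and sets out from 6: NaBH4 should give the cis-flavan-4-ol F4, and dehydration with the Burgess reagent the flav-3-ene F5. DMDO should epoxidise anti to the C2 aryl group to the epoxide F6, and acid-catalysed hydrolysis (trans opening at the benzylic C4) returns to the route at diol 10.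

Further compounds
F1 | step 3 | 1-[4-(benzyloxy)-2-{[3,4-bis(benzyloxy)benzyl]oxy}phenyl]vinyl acetate | CC(=O)OC(=C)c1ccc(OCc2ccccc2)cc1OCc1ccc(OCc2ccccc2)c(OCc2ccccc2)c1
F2 | step 3 | racemic 7-(benzyloxy)-2-[3,4-bis(benzyloxy)phenyl]-2,3-dihydro-4H-chromen-4-one | C(c1ccccc1)Oc1ccc2c(c1)OC(c1ccc(OCc3ccccc3)c(OCc3ccccc3)c1)CC2=O
F3 | step 3 | (2R,4R)-7-(benzyloxy)-2-[3,4-bis(benzyloxy)phenyl]chroman-4-ol (2,4-cis, by-product of the resolution) | C(c1ccccc1)Oc1ccc2c(c1)O[C@@H](c1ccc(OCc3ccccc3)c(OCc3ccccc3)c1)C[C@H]2O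
F4 | step 4 | (2S,4S)-7-(benzyloxy)-2-[3,4-bis(benzyloxy)phenyl]chroman-4-ol (2,4-cis) | C(c1ccccc1)Oc1ccc2c(c1)O[C@H](c1ccc(OCc3ccccc3)c(OCc3ccccc3)c1)C[C@@H]2O
F5 | step 4 | (2S)-7-(benzyloxy)-2-[3,4-bis(benzyloxy)phenyl]-2H-chromene | C(c1ccccc1)Oc1ccc2c(c1)O[C@H](c1ccc(OCc3ccccc3)c(OCc3ccccc3)c1)C=C2
F6 | step 4 | 3,4-epoxide of F5, oxirane oxygen anti to the C2 aryl group | C(c1ccccc1)Oc1ccc2c(c1)O[C@H](c1ccc(OCc3ccccc3)c(OCc3ccccc3)c1)[C@H]3O[C@@H]23
F7 | step 8 | (2R,3R,4R)-7-(benzyloxy)-2-[3,4-bis(benzyloxy)phenyl]chromane-3,4-diyl diacetate | C(c1ccccc1)Oc1ccc2c(c1)O[C@H](c1ccc(OCc3ccccc3)c(OCc3ccccc3)c1)[C@@H](OC(C)=O)[C@@H]2OC(C)=O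
F8 | step 8 | 3-O-acetate (upper unit) of compound 14 | C(c1ccccc1)Oc1ccc2c(c1)O[C@H](c1ccc(OCc3ccccc3)c(OCc3ccccc3)c1)[C@@H](OC(C)=O)[C@@H]2c1c(OCc3ccccc3)c(Br)c2c(c1OCc1ccccc1)C[C@H](O)[C@@H](c1cc(OCc3ccccc3)c(OCc3ccccc3)c(OCc3ccccc3)c1)O2
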